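At 12.0 h the larch run reads 32% of target and the alder run, with twice the free catalyst, reads 32%. Larch then stays level: 36% at 60.0 h, 37% at 96.0 h, 34% at 144 h. That last dip of 3 percentage points is twice the scatter, so this reckoning takes it as noise and puts target at 8.0 d near the mean of those readings, 35.7%.

| flask | starting material | reagent | free catalyst | remark | time |
|---|---|---|---|---|---|
| larch | 0.20 M | 0.26 M | 1 mM | the very flask that is asked about, followed so far |  |
| alder | 0.20 M | 0.26 M | 2 mM | run made earlier |  |
| flask | 0.20 M | 0.260 M | 1.0 mM |  | 8.0 d |

| run | time / h | target / % |
|---|---|---|
| larch | 12.0 | 32 |
| larch | 20.0 | 33 |
| larch | 30.0 | 34 |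
| larch | 60.0 | 36 |
| larch | 96.0 | 37 |
| larch | 144 | 34 |
| alder | 3.00 | 12 |
| alder | 6.00 | 25 |
| alder | 10.0 | 31 |
| alder | 12.0 | 32 |
| alder | 15.0 | 34 |
| alder | 20.0 | 37 |

(scatter of a reading: 1.5 percentage points)

- gamma: at 8.0 d add reagent, 100% of the amount charged, then wait 2.5 d
- zeta: at 8.0 d take out 90% of the target then present, then wait 2.5 d
- beta: change nothing and wait 2.5 d more
- eta: at 8.0 d add free catalyst, 100% of the amount charged, then wait 2.5 d

- removed target is counted in
- the earlier runs were read with a standard deviation of 1.5 percentage points
- on the list of suspects stand: starting material + reagent <-> target; starting material + reagent <-> isomer of the product A; target + free catalyst <-> isomer of the product A + free catalyst; reagent + free catalyst <-> idle complex; starting material + free catalyst -> spent catalyst; target <-> isomer of the product B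
- additions bring no volume worth counting

1. target, in percent of the starting material first charged, at 8.0 d
2. the option that brings most further target ("none" if no option brings more than 2 percentage points) (gamma / zeta / beta / eta / none)
3. target present, with what was taken out counted in, in percent of the starting material first charged, after gamma
4. target present, with what was taken out counted in, in percent of the starting material first charged, after beta

The bench rule for a plateau is to add more reagent. On the level stretch of the larch run this reckoning takes the forward and back rates of starting material + reagent <-> target as about equal, so each action can be judged by the push, the forward rate over the back rate just after the action. Taking out the target gives a push of 10.0. If target were the sole product, reagent left would be 0.186 M, and doubling the charge would give a push of 2.40. The isomers on the list may have drawn on reagent too, but starting material, charged at less than the reagent, is the limiting reagent, so reagent left stays near or above 0.0600 M, where the push is 5.33. The bench rule would match removal only with reagent left at 0.0289 M, and the floor lies higher than that. Both pushes drift back to 1 as the flask levels again, so they rank the options without giving yields. This reckoning ranks zeta first, ahead of gamma.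

The forecast differs. It gives 32.5% now, 31.5% after waiting, 50% after gamma, and says “Gamma is best, narrowly”.

The flask gives 35.8% now, 35.9% after waiting and 40.6% after gamma. Zeta gains 19 points and gamma 4.8 points, so the best option is zeta. Reagent left in the flask at 192 h is 37% of its charge, which makes gamma's push 3.73, below removal's 10.0.

    starting material + reagent ⇌ target (K = 22.0 L mol⁻¹, k = 0.300 L mol⁻¹ h⁻¹)
    starting material + reagent ⇌ isomer of the product A (K = 11.0 L mol⁻¹, k = 0.190 L mol⁻¹ h⁻¹)
    target + free catalyst ⇌ isomer of the product A + free catalyst, rate k3*[free catalyst]*[target] forward; the back reaction follows from the equilibrium constant (k = 17.0 L mol⁻¹ h⁻¹)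
    reagent + free catalyst ⇌ idle complex, settled at all times (K = 5.20 L mol⁻¹)
    starting material + free catalyst → spent catalyst (k = 0.330 L mol⁻¹ h⁻¹)
    target ⇌ isomer of the product B (K = 0.790, k = 0.0310 h⁻¹)

A neighbouring flask, charged from the start with 0.44 M of reagent, takes the same reckoning. Its charge above that of the flask, set on the reagent left in the flask, gives a push of 2.89, less than gamma's. The neighbouring flask's target stands at 40.3% at 192 h, a gain of 4.5 points, smaller than gamma's, with starting material down to 7.24%.

(The data were computed for an exercise, noise included.)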